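# Proposed total synthesis of calycopterin

## Analysis of the target

Calycopterin (15) is a flavone: a 4H-chromen-4-one (rings A and C) with a 4-hydroxyphenyl ring B on C2, methoxy groups on C3, C6, C7 and C8, and free hydroxyls on C5 and C4'. It has no stereocentre, so the problem is one of substitution pattern and oxidation level only. Ring A is hexasubstituted and carries five oxygen atoms (O1 on C8a and the oxygens on C5, C6, C7 and C8); of the four exocyclic ones only the C5 oxygen, peri to the C4 carbonyl, must stay unmethylated. The sensitive parts are the electron-rich ring A (oxidation, Lewis-acid demethylation next to the carbonyl), the two phenols, and the pyranone, which opens under strong alkali. The difficulty is to build the fully substituted ring C with its 3-methoxy enol ether while telling the C5 oxygen apart from its neighbours. The strategy rests on the fact that C3 is a lone carbon bearing nothing but a methoxy group, and that both of its neighbours are acyl carbons in disguise: C4 is an aroyl carbon on C4a of ring A, and C2, together with O1 and ring B, is a 4-hydroxybenzoate ester of the phenolic oxygen on C8a. In addition, a ring A fragment with oxygen on both C5 and C8a and methoxyls on C6, C7 and C8 has a mirror plane through C4a and C7, so the two ortho oxygens are equivalent until ring C closes.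

## Retrosynthetic reasoning

**15 back to 14 and 13.** The last bonds cut are the two protecting-group bonds. In 14 the 4'-oxygen is a benzyl ether; in 13 the C5 oxygen is in addition a 4-(benzyloxy)benzoyl ester. The C5 ester is not an extra protecting group but what is left over from the key step. The benzyl ether is chosen for ring B because it is inert to the basic ylide, to the aldehyde oxidation and to acid chloride formation. Forward, carbonate-mediated methanolysis has to cleave one aryl ester without opening the pyranone, and hydrogenolysis has to remove the benzyl group without reducing C2=C3.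

**13 back to 8 and 10 (key disconnection).** Ring C is opened by cutting C2=C3 and C3–C4. These two bonds isolate C3 as a one-carbon piece that already carries its methoxy group, ylide 10. Everything else stays in one aromatic piece, acid chloride 8, in which C4 is the acyl chloride carbon and C2 is the carbonyl carbon of an ester on the ortho oxygen. Cutting O1–C2 or C4–C4a instead would need a separately made three-carbon piece bearing ring B and prior differentiation of the two ortho oxygens of ring A. The gain is convergence, a C3 methoxy that needs no late enol methylation, and automatic masking of the future C5 hydroxyl, because 8 has two identical ortho esters related by the mirror plane of ring A. Forward, 10 must be acylated on carbon by the acid chloride and not by the aryl esters (giving phosphonium salt 11), and the derived keto ylide 12 must olefinate an ester carbonyl with phosphorus leaving as its oxide.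

**10 back to 9.** The ylide cannot be stored and is made in the flask by deprotonation of commercial salt 9. One equivalent of 9 is returned in the key step, because a second equivalent of 10 acts as the base.

**8 back to 7, 6, and 4 plus 5.** The acid chloride comes from acid 7. The carboxyl carbon is traced to the formyl group of 6 rather than introduced at the acid level. A direct carboxylation of 3 would save a step, but it would place a carboxyl group between two free hydroxyls on a very electron-rich ring, an arrangement that decarboxylates readily and complicates O-acylation. The two ester C–O bonds are therefore cut at the aldehyde stage, to dihydroxy aldehyde 4 and two equivalents of commercial acid chloride 5. The Pinnick oxidation is placed after acylation, when no free phenol is left.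

**4 back to 3.** The C–C bond to the formyl carbon is cut. Diol 3 has a single ring C–H, flanked by both hydroxyls, so the formylation has no regiochemical choice.

**3 back to 2 and 1.** The two phenolic C–O bonds are traced to C–Br bonds, and these to the C–H bonds at C4 and C6 of commercial 1. Those are the two positions activated by the outer methoxy groups; the remaining C–H lies between them and becomes the formylation site. Forward, this needs a double electrophilic bromination and a double palladium-catalysed hydroxylation.

## Alternatives that were turned down

**Alternative 1: gold carbene closure of C4–C4a.**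
- Disconnection: the C4–C4a bond, with ring C traced back to the terminal alkyne of a propargylic ether of the ring A phenol, namely racemic 1-(benzyloxy)-5-({1-[4-(benzyloxy)phenyl]prop-2-yn-1-yl}oxy)-2,3,4-trimethoxybenzene A1.
- Forward key step: the catalyst Ph3PAuNTf2 A2, a complex of monovalent gold, activates the alkyne of A1, and the oxidant 8-methylquinoline N-oxide A3 transfers its oxygen to the internal alkyne carbon. The α-oxo gold carbene then attacks the only C–H position of ring A and gives racemic 5-(benzyloxy)-2-[4-(benzyloxy)phenyl]-6,7,8-trimethoxychroman-3-one A4.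
- For: the ring closure uses a C–H bond, has no regiochemical choice, and needs no carboxyl carbon on ring A. A2 is needed only in catalytic amount, whereas A3 is consumed in stoichiometric amount. A1 derives from diol 3.
- Against: A4 is at the wrong oxidation pattern. Its carbonyl is on C3, C4 is a methylene and C2 is a needless sp3 stereocentre. Reaching the flavone needs oxidation of C4 to the ketone level, O-methylation of the C3 enol and removal of two benzyl groups, at least three further steps. Before the key step, 3 has to be desymmetrised by a statistical monobenzylation and then O-alkylated at a centre that is both benzylic and propargylic and ionises easily. In the key step the electron-rich arene of A1 can add to the gold-activated alkyne directly (hydroarylation to a 2H-chromene) before A3 delivers its oxygen.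
- Comparison: Alternative 1 is stronger in the catalytic C–H ring closure. The chosen strategy delivers the C4 carbonyl, the C3 methoxy and C2=C3 at their final oxidation level in one step, uses both phenols of 3 symmetrically, and needs only two deprotections afterwards.

**Alternative 2: aryne insertion into an acrylic acid C–O bond.**
- Disconnection: C8a–O1, C4a–C4 and O1–C2, leading to the aryne precursor 2,3,4,5-tetramethoxy-6-(trimethylsilyl)phenyl trifluoromethanesulfonate A5 and to 3-[4-(benzyloxy)phenyl]-2,3-dimethoxyprop-2-enoic acid A6.
- Forward key step: a fluoride source releases the symmetric aryne from A5. The carboxylate of A6 adds to it, the aryl anion attacks the acyl carbon (formal insertion into the acyl C–O bond), and the phenoxide so formed displaces the β-methoxy group. The product is 2-[4-(benzyloxy)phenyl]-3,5,6,7,8-pentamethoxy-4H-chromen-4-one A7.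
- For: it is the most convergent plan, with three bonds and ring C formed in one step, and the symmetric aryne has no regiochemical issue. A single Lewis-acid step could in principle remove both the benzyl group and the C5 methyl group of A7 at the end.
- Against: A5 is itself a hexasubstituted benzene that needs a multistep preparation. Both aryne carbons are flanked by methoxy groups. The aryl anion can be protonated by the acid A6, which gives a simple aryl ester instead of insertion. A6 is a tetrasubstituted acrylic acid. After A7, the C5 methyl ether must be distinguished from four others by chelation-controlled demethylation, and the C3 methoxy also sits next to the carbonyl.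
- Comparison: Alternative 2 is stronger on convergence and on bonds formed per step. The chosen strategy has a C5 oxygen that is differentiated by symmetry with no selective demethylation, and a precursor assembled from a commodity arene by simple aromatic chemistry.

**Alternative 3: ring A from a cyclobutenone electrocyclic cascade.**
- Disconnection: the C4a–C5 bond and the whole of ring A, traced to dimethyl squarate A8 through racemic 4-{6-[4-(benzyloxy)phenyl]-5-methoxy-4-oxo-4H-pyran-2-yl}-2,3,4-trimethoxycyclobut-2-en-1-one A9.
- Forward key step: heating A9 opens the four-membered ring to a dienylketene. Its ketene carbon bonds to the C–H carbon of the pyranone in a six-electron electrocyclisation, and tautomerisation gives 4'-O-benzylcalycopterin A10, which has the same structure as 14.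
- For: ring A is built with every oxygen in place, and the C5 hydroxyl arises from the ketene oxygen, so it is differentiated without any protecting group. From A10 only debenzylation remains.
- Against: A9 needs a 2-aryl-3-methoxy-4-pyranone that is nucleophilic at C6 in the presence of its own carbonyl, its addition to A8, and O-methylation of a tertiary alkoxide. The fully substituted pyranone must be made first, which is the same ring C problem in another form. The count of steps is the highest of the four.
- Comparison: Alternative 3 is stronger on the C5 differentiation and its key step product A10 is one step from the target. The chosen strategy is much shorter before its key step and forms ring C and the C3 methoxy together.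

Key step: step 7

Remark on the chemistry: ylide 10 is assumed to be used as its freshly made THF solution, with the sodium chloride and amine by-products of its formation left in the flask.

## Route

**Step 1**
Reactants: 1 1,2,3-trimethoxybenzene
Product: 2 1,5-dibromo-2,3,4-trimethoxybenzene
Conditions: NBS (2.2 equiv), MeCN, 0 °C to 50 °C
Reagents that add atoms: N-bromosuccinimide, O=C1CCC(=O)N1Br
Why: Electrophilic aromatic bromination; C4 and C6 of 1 are each ortho to one outer methoxy and para to the other, whereas C5 is para only to the twisted central methoxy, and the first bromine is meta to the second site, so the 4,6-dibromide should form selectively.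

**Step 2**
Reactants: 2 1,5-dibromo-2,3,4-trimethoxybenzene
Product: 3 4,5,6-trimethoxybenzene-1,3-diol
Conditions: Pd2(dba)3 (cat.), tBuXPhos (cat.), KOH (6 equiv), degassed 1,4-dioxane/H2O, 100 °C; then aq. HCl
Reagents that add atoms: potassium hydroxide, [K+].[OH-]
Why: Palladium-catalysed C–O coupling of aryl bromides with hydroxide (Buchwald-type hydroxylation) on a zerovalent palladium catalyst with a bulky biarylphosphine; each bromide has one ortho substituent only and the second bromide is meta to the first phenoxide, so it is not strongly deactivated, and acidification under inert gas should give the diol.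

**Step 3**
Reactants: 3 4,5,6-trimethoxybenzene-1,3-diol
Product: 4 2,6-dihydroxy-3,4,5-trimethoxybenzaldehyde
Conditions: POCl3, DMF, MeCN, 0 °C to rt; then H2O, 50 °C
Reagents that add atoms: N,N-dimethylformamide, CN(C)C=O; water, O
Why: Vilsmeier–Haack formylation; the only ring C–H is ortho to both hydroxyls and para to the central methoxy, so the chloroiminium ion can attack only there, and warm water hydrolyses the aryl iminium salt and any O-formyl group to the chelated aldehyde.

**Step 4**
Reactants: 4 2,6-dihydroxy-3,4,5-trimethoxybenzaldehyde; 5 4-(benzyloxy)benzoyl chloride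
Product: 6 2-formyl-4,5,6-trimethoxy-1,3-phenylene bis[4-(benzyloxy)benzoate]
Conditions: 5 (2.4 equiv), Et3N, DMAP (cat.), CH2Cl2, 0 °C to rt
Reagents that add atoms: none
Why: DMAP-catalysed O-acylation of phenols by an acid chloride; at the aldehyde stage no carboxyl group competes, and the N-acylpyridinium ion is reactive enough for the two hydrogen-bonded, flanked hydroxyls.

**Step 5**
Reactants: 6 2-formyl-4,5,6-trimethoxy-1,3-phenylene bis[4-(benzyloxy)benzoate]
Product: 7 2,6-bis{[4-(benzyloxy)benzoyl]oxy}-3,4,5-trimethoxybenzoic acid
Conditions: NaClO2, NaH2PO4, 2-methyl-2-butene, t-BuOH/THF/H2O, 0 °C to rt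
Reagents that add atoms: sodium chlorite, [Na+].[O-]Cl=O
Why: Pinnick oxidation; buffered chlorous acid oxidises the aldehyde without touching aryl esters or benzyl ethers, ring A has no free position for chlorination, and 2-methyl-2-butene traps the hypochlorous acid formed.

**Step 6**
Reactants: 7 2,6-bis{[4-(benzyloxy)benzoyl]oxy}-3,4,5-trimethoxybenzoic acid
Product: 8 2,6-bis{[4-(benzyloxy)benzoyl]oxy}-3,4,5-trimethoxybenzoyl chloride
Conditions: (COCl)2, DMF (cat.), CH2Cl2, 0 °C to rt; evaporate, use crude
Reagents that add atoms: oxalyl chloride, O=C(Cl)C(=O)Cl
Why: Acid chloride formation through the catalytic chloroiminium intermediate; the conditions are neutral and anhydrous, so both aryl esters and both benzyl ethers should survive, as they do in O-acylsalicyloyl chlorides.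

**Step 7**
Reactants: 8 2,6-bis{[4-(benzyloxy)benzoyl]oxy}-3,4,5-trimethoxybenzoyl chloride; 9 (methoxymethyl)triphenylphosphonium chloride
Product: 13 2-[4-(benzyloxy)phenyl]-3,6,7,8-tetramethoxy-4-oxo-4H-chromen-5-yl 4-(benzyloxy)benzoate, via methoxymethylenetriphenylphosphorane 10 (not isolated), via acylphosphonium chloride 11 (not isolated), via keto ylide 12 (not isolated)
Conditions: 9 (2.2 equiv), NaHMDS (2.1 equiv), THF, 0 °C; then 8 added slowly, −78 °C to rt; then 65 °C
Reagents that add atoms: none
Why: Two equivalents of ylide 10 are needed: the first attacks the acid chloride carbon of 8 (C-acylation of a phosphorus ylide) to form C3–C4 in phosphonium salt 11, and the second removes the now acidic C3 proton to give the keto-stabilised α-methoxy ylide 12. The ylide carbon of 12 then adds to the carbonyl of one ortho aroyl ester through a six-membered arrangement, and the oxaphosphetane collapses with loss of Ph3P=O, an intramolecular Wittig olefination of an ester carbonyl that forms C2=C3. Ring C is closed in a 6-exo-trig mode, with the ester oxygen becoming O1 and the former ester carbonyl carbon becoming C2. The closest known reaction type is the chromone synthesis from O-acylsalicylic acid derivatives and phosphorus ylides through acylphosphoranes; the α-methoxy group on the ylide and the second ortho substituent on the acid chloride are what is new for this substrate. No stereocentre is formed. The selectivity needed is attack of 10 on the acid chloride in preference to the two aryl esters, which should follow from the much higher electrophilicity of the acid chloride at −78 °C and from the deactivation of the ester carbonyls by their para benzyloxy groups; slow addition of 8 keeps 10 in excess so that 11 is deprotonated at once. The two aroyl esters of 12 are related by the mirror plane of ring A, so either one gives the same product and the other stays on as the mask of the C5 hydroxyl. Heating is applied at the end because 12 is a stabilised ylide and an ester carbonyl is a weak electrophile.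

**Step 8**
Reactants: 13 2-[4-(benzyloxy)phenyl]-3,6,7,8-tetramethoxy-4-oxo-4H-chromen-5-yl 4-(benzyloxy)benzoate
Product: 14 2-[4-(benzyloxy)phenyl]-5-hydroxy-3,6,7,8-tetramethoxy-4H-chromen-4-one (4'-O-benzylcalycopterin)
Conditions: K2CO3 (1.5 equiv), MeOH/THF, rt; then aq. NH4Cl
Reagents that add atoms: none
Why: Base-mediated methanolysis (transesterification) of an aryl ester; the only ester in 13 has a phenoxide peri to the carbonyl as leaving group, while the benzyl and methyl ethers and the chromone are inert to carbonate in methanol at room temperature.

**Step 9**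
Reactants: 14 2-[4-(benzyloxy)phenyl]-5-hydroxy-3,6,7,8-tetramethoxy-4H-chromen-4-one
Product: 15 calycopterin, 5-hydroxy-2-(4-hydroxyphenyl)-3,6,7,8-tetramethoxy-4H-chromen-4-one
Conditions: H2 (1 atm), Pd/C, EtOAc/MeOH, rt
Reagents that add atoms: none
Why: Catalytic hydrogenolysis of a benzyl aryl ether; the tetrasubstituted C2=C3 bond is part of a vinylogous ester and should not be reduced at one atmosphere, and no other reducible group is present.

## Compound list

1 | 1,2,3-trimethoxybenzene | COc1cccc(OC)c1OC | starting material
2 | 1,5-dibromo-2,3,4-trimethoxybenzene | COc1c(Br)cc(Br)c(OC)c1OC | intermediate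
3 | 4,5,6-trimethoxybenzene-1,3-diol | COc1c(O)cc(O)c(OC)c1OC | intermediate
4 | 2,6-dihydroxy-3,4,5-trimethoxybenzaldehyde | COc1c(O)c(C=O)c(O)c(OC)c1OC | intermediate
5 | 4-(benzyloxy)benzoyl chloride | O=C(Cl)c1ccc(OCc2ccccc2)cc1 | starting material
6 | 2-formyl-4,5,6-trimethoxy-1,3-phenylene bis[4-(benzyloxy)benzoate] | COc1c(OC)c(OC(=O)c2ccc(OCc3ccccc3)cc2)c(C=O)c(OC(=O)c2ccc(OCc3ccccc3)cc2)c1OC | intermediate
7 | 2,6-bis{[4-(benzyloxy)benzoyl]oxy}-3,4,5-trimethoxybenzoic acid | COc1c(OC)c(OC(=O)c2ccc(OCc3ccccc3)cc2)c(C(=O)O)c(OC(=O)c2ccc(OCc3ccccc3)cc2)c1OC | intermediate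
8 | 2,6-bis{[4-(benzyloxy)benzoyl]oxy}-3,4,5-trimethoxybenzoyl chloride | COc1c(OC)c(OC(=O)c2ccc(OCc3ccccc3)cc2)c(C(=O)Cl)c(OC(=O)c2ccc(OCc3ccccc3)cc2)c1OC | intermediate
9 | (methoxymethyl)triphenylphosphonium chloride | COC[P+](c1ccccc1)(c1ccccc1)c1ccccc1.[Cl-] | starting material
10 | methoxymethylenetriphenylphosphorane | COC=P(c1ccccc1)(c1ccccc1)c1ccccc1 | intermediate
11 | [2-(2,6-bis{[4-(benzyloxy)benzoyl]oxy}-3,4,5-trimethoxyphenyl)-1-methoxy-2-oxoethyl]triphenylphosphonium chloride, racemic | COc1c(OC)c(OC(=O)c2ccc(OCc3ccccc3)cc2)c(C(=O)C(OC)[P+](c2ccccc2)(c2ccccc2)c2ccccc2)c(OC(=O)c2ccc(OCc3ccccc3)cc2)c1OC.[Cl-] | intermediate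
12 | 2-[2-methoxy-2-(triphenyl-λ5-phosphanylidene)acetyl]-4,5,6-trimethoxy-1,3-phenylene bis[4-(benzyloxy)benzoate] | COc1c(OC)c(OC(=O)c2ccc(OCc3ccccc3)cc2)c(C(=O)C(OC)=P(c2ccccc2)(c2ccccc2)c2ccccc2)c(OC(=O)c2ccc(OCc3ccccc3)cc2)c1OC | intermediate
13 | 2-[4-(benzyloxy)phenyl]-3,6,7,8-tetramethoxy-4-oxo-4H-chromen-5-yl 4-(benzyloxy)benzoate | COc1c(OC)c(OC(=O)c3ccc(OCc4ccccc4)cc3)c2c(=O)c(OC)c(-c3ccc(OCc4ccccc4)cc3)oc2c1OC | intermediate
14 | 2-[4-(benzyloxy)phenyl]-5-hydroxy-3,6,7,8-tetramethoxy-4H-chromen-4-one | COc1c(OC)c(O)c2c(=O)c(OC)c(-c3ccc(OCc4ccccc4)cc3)oc2c1OC | intermediate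
15 | calycopterin, 5-hydroxy-2-(4-hydroxyphenyl)-3,6,7,8-tetramethoxy-4H-chromen-4-one | COc1c(OC)c(O)c2c(=O)c(OC)c(-c3ccc(O)cc3)oc2c1OC | target

## Step count and risk

Total step count: 9. Longest linear sequence: 9 steps (1 to 15); 5 and 9 are commercial and enter directly.

**Step 7 (key step).** Two processes are the most likely to go wrong. The non-stabilised ylide 10 may attack the aryl ester carbonyls in competition with the hindered, doubly ortho-substituted acid chloride. The stabilised, fully substituted ylide 12 may fail to olefinate the ester carbonyl, so that acyl transfer or plain hydrolysis on work-up takes over. The fallback forms C2–C3 by enolate acylation instead of olefination and still uses the symmetry of ring A. It sets out from 3 and comes back at 13. Hoesch acylation of 3 with methoxyacetonitrile (ZnCl2, HCl gas, Et2O, 0 °C) should give 1-(2,6-dihydroxy-3,4,5-trimethoxyphenyl)-2-methoxyethan-1-iminium chloride F1. Warm water hydrolyses it to 1-(2,6-dihydroxy-3,4,5-trimethoxyphenyl)-2-methoxyethan-1-one F2. Double aroylation with 5 (Et3N, DMAP, CH2Cl2) gives 2-(methoxyacetyl)-4,5,6-trimethoxy-1,3-phenylene bis[4-(benzyloxy)benzoate] F3. LiHMDS in THF (−78 to 0 °C) moves one aroyl group to the α-carbon in a Baker–Venkataraman rearrangement, giving racemic 2-{3-[4-(benzyloxy)phenyl]-2-methoxy-3-oxopropanoyl}-3-hydroxy-4,5,6-trimethoxyphenyl 4-(benzyloxy)benzoate F4. AcOH with catalytic H2SO4 at 60 °C then closes ring C by cyclodehydration to 13.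

**Step 2.** Incomplete coupling at the second bromide, hydrodebromination, and air oxidation of the electron-rich diphenoxide in hot alkali are the likely failures. The fallback makes the C–O bonds by borylation and oxidation under brief, cold basic conditions. It sets out from 2 and comes back at 3. Miyaura borylation (B2pin2, Pd(dppf)Cl2, KOAc, 1,4-dioxane, 90 °C) gives 2,2'-(4,5,6-trimethoxy-1,3-phenylene)bis(4,4,5,5-tetramethyl-1,3,2-dioxaborolane) F5. Oxidation with H2O2 and NaOH at 0 °C, followed by acidification, gives 3.

**Step 3.** Low conversion at a ring position crowded between two hydroxyls, O-formylation, and decomposition of the electron-rich diol under the acidic chloroiminium conditions are the concerns. The fallback replaces electrophilic substitution by directed ortho-metalation. It sets out from 3 and comes back at 4. Chloromethyl methyl ether and iPr2NEt give 1,5-bis(methoxymethoxy)-2,3,4-trimethoxybenzene F6. n-BuLi in THF at 0 °C removes the ring proton flanked by the two methoxymethoxy groups to give [2,6-bis(methoxymethoxy)-3,4,5-trimethoxyphenyl]lithium F7. DMF converts it into 2,6-bis(methoxymethoxy)-3,4,5-trimethoxybenzaldehyde F8. HCl in MeOH removes both acetals to give 4.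

**Step 5.** Slow oxidation of an aldehyde shielded by two ortho aroyloxy groups may let aryl ester hydrolysis or acyl migration gain ground in the aqueous buffer. The fallback brings the carbon in at the acid oxidation level before acylation, and also bypasses steps 3 and 4. It sets out from 3 and comes back at 7. Kolbe–Schmitt carboxylation (KHCO3, CO2, H2O, 60 to 100 °C, cold acidification) gives 2,6-dihydroxy-3,4,5-trimethoxybenzoic acid F9, which is used at once because it is expected to decarboxylate easily. Acylation with 5 (3.3 equiv) in pyridine gives 2,6-bis{[4-(benzyloxy)benzoyl]oxy}-3,4,5-trimethoxybenzoic 4-(benzyloxy)benzoic anhydride F10. Aqueous pyridine opens the anhydride at its less hindered carbonyl to give 7.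

## Further compounds

F1 | step 7 | 1-(2,6-dihydroxy-3,4,5-trimethoxyphenyl)-2-methoxyethan-1-iminium chloride | COCC(=[NH2+])c1c(O)c(OC)c(OC)c(OC)c1O.[Cl-]
F2 | step 7 | 1-(2,6-dihydroxy-3,4,5-trimethoxyphenyl)-2-methoxyethan-1-one | COCC(=O)c1c(O)c(OC)c(OC)c(OC)c1O
F3 | step 7 | 2-(methoxyacetyl)-4,5,6-trimethoxy-1,3-phenylene bis[4-(benzyloxy)benzoate] | COCC(=O)c1c(OC(=O)c2ccc(OCc3ccccc3)cc2)c(OC)c(OC)c(OC)c1OC(=O)c1ccc(OCc2ccccc2)cc1
F4 | step 7 | 2-{3-[4-(benzyloxy)phenyl]-2-methoxy-3-oxopropanoyl}-3-hydroxy-4,5,6-trimethoxyphenyl 4-(benzyloxy)benzoate, racemic | COC(C(=O)c1ccc(OCc2ccccc2)cc1)C(=O)c1c(O)c(OC)c(OC)c(OC)c1OC(=O)c1ccc(OCc2ccccc2)cc1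
F5 | step 2 | 2,2'-(4,5,6-trimethoxy-1,3-phenylene)bis(4,4,5,5-tetramethyl-1,3,2-dioxaborolane) | COc1c(B2OC(C)(C)C(C)(C)O2)cc(B2OC(C)(C)C(C)(C)O2)c(OC)c1OC
F6 | step 3 | 1,5-bis(methoxymethoxy)-2,3,4-trimethoxybenzene | COCOc1cc(OCOC)c(OC)c(OC)c1OC
F7 | step 3 | [2,6-bis(methoxymethoxy)-3,4,5-trimethoxyphenyl]lithium | [Li]c1c(OCOC)c(OC)c(OC)c(OC)c1OCOC
F8 | step 3 | 2,6-bis(methoxymethoxy)-3,4,5-trimethoxybenzaldehyde | COCOc1c(C=O)c(OCOC)c(OC)c(OC)c1OC
F9 | step 5 | 2,6-dihydroxy-3,4,5-trimethoxybenzoic acid | COc1c(O)c(C(=O)O)c(O)c(OC)c1OC
F10 | step 5 | 2,6-bis{[4-(benzyloxy)benzoyl]oxy}-3,4,5-trimethoxybenzoic 4-(benzyloxy)benzoic anhydride | COc1c(OC)c(OC(=O)c2ccc(OCc3ccccc3)cc2)c(C(=O)OC(=O)c2ccc(OCc3ccccc3)cc2)c(OC(=O)c2ccc(OCc3ccccc3)cc2)c1OC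
A1 | alternative 1 | 1-(benzyloxy)-5-({1-[4-(benzyloxy)phenyl]prop-2-yn-1-yl}oxy)-2,3,4-trimethoxybenzene, racemic | C#CC(Oc1cc(OCc2ccccc2)c(OC)c(OC)c1OC)c1ccc(OCc2ccccc2)cc1
A2 | alternative 1 | (triphenylphosphine)gold bis(trifluoromethanesulfonyl)imide, Ph3PAuNTf2 | FC(F)(F)S(=O)(=O)N([Au-][P+](c1ccccc1)(c1ccccc1)c1ccccc1)S(=O)(=O)C(F)(F)F
A3 | alternative 1 | 8-methylquinoline N-oxide | Cc1cccc2ccc[n+]([O-])c12
A4 | alternative 1 | 5-(benzyloxy)-2-[4-(benzyloxy)phenyl]-6,7,8-trimethoxychroman-3-one, racemic | O=C1Cc2c(OCc3ccccc3)c(OC)c(OC)c(OC)c2OC1c1ccc(OCc2ccccc2)cc1
A5 | alternative 2 | 2,3,4,5-tetramethoxy-6-(trimethylsilyl)phenyl trifluoromethanesulfonate | COc1c(OC)c(OC)c(OS(=O)(=O)C(F)(F)F)c([Si](C)(C)C)c1OC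
A6 | alternative 2 | 3-[4-(benzyloxy)phenyl]-2,3-dimethoxyprop-2-enoic acid, either alkene geometry | COC(C(=O)O)=C(OC)c1ccc(OCc2ccccc2)cc1
A7 | alternative 2 | 2-[4-(benzyloxy)phenyl]-3,5,6,7,8-pentamethoxy-4H-chromen-4-one | COc1c(OC)c(OC)c2c(=O)c(OC)c(-c3ccc(OCc4ccccc4)cc3)oc2c1OC
A8 | alternative 3 | dimethyl squarate, 3,4-dimethoxycyclobut-3-ene-1,2-dione | COC1=C(OC)C(=O)C1=O
A9 | alternative 3 | 4-{6-[4-(benzyloxy)phenyl]-5-methoxy-4-oxo-4H-pyran-2-yl}-2,3,4-trimethoxycyclobut-2-en-1-one, racemic | COC1=C(OC)C(OC)(c2cc(=O)c(OC)c(-c3ccc(OCc4ccccc4)cc3)o2)C1=O
A10 | alternative 3 | 4'-O-benzylcalycopterin, same structure as 14 | COc1c(OC)c(O)c2c(=O)c(OC)c(-c3ccc(OCc4ccccc4)cc3)oc2c1OC
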